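The cyclohex-2-enone ring (numbered from the ketone carbon, C1) is opened between C3, the β-carbon of the enone, and C4, the ring methylene on the carbinol carbon C5. The precursor carries on C5 an iodomethyl group (C4) and a terminal ynone arm (C6–C1–C2≡C3), while the C5 oxygen and the 2-oxoalkyl side chain are masked together as a 2-isoxazoline. A primary C4 radical adds 6-endo-dig to the electrophilic ynone terminus, closing the carbocycle and creating the cis-enone in one operation. C5 is set earlier by a tartrate-controlled, hydroxyl-directed nitrile oxide cycloaddition that also brings in the linoleyl chain; its directing CH2OH becomes C4. N–O cleavage finally releases the aldol.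

Key step: step 9

Assumption: the facial sense of the zinc/tartrate-mediated nitrile oxide cycloaddition known for allyl alcohol ((R,R)-tartrate gives the (R)-5-(hydroxymethyl)isoxazoline) is taken to hold for the 2-substituted allylic alcohol 6, where the same spatial arrangement is named S because the extra arm changes the priorities; should the sense prove reversed, (S,S)-diisopropyl tartrate is used.

Remark: 4–6 are racemic at the carbinol carbon of the alkynyl arm, so 12–14 are carried as a pair of epimers at that carbon; it becomes the C1 carbonyl in step 8.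

Step 1
Reactants: 1 ethyl 2-(bromomethyl)prop-2-enoate; 2 3-(trimethylsilyl)prop-2-ynal
Product: 4 ethyl 4-hydroxy-2-methylidene-6-(trimethylsilyl)hex-5-ynoate (racemic), via allylzinc bromide 3 (not isolated)
Conditions: Zn dust, THF/sat. aq. NH4Cl, 0 °C to rt
Reagents that add atoms: none
Why: Zinc inserts into the allylic C–Br bond and the resulting allylzinc adds to the ynal carbonyl (Barbier allylation), giving the homoallylic alcohol as a racemate, which is harmless because this carbinol carbon becomes the C1 ketone in step 8.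

Step 2
Reactants: 4 ethyl 4-hydroxy-2-methylidene-6-(trimethylsilyl)hex-5-ynoate
Product: 5 ethyl 4-[(tert-butyldimethylsilyl)oxy]-2-methylidene-6-(trimethylsilyl)hex-5-ynoate (racemic)
Conditions: TBSCl, imidazole, DMF, rt
Reagents that add atoms: tert-butyl(chloro)dimethylsilane (TBSCl), CC(C)(C)[Si](C)(C)Cl
Why: Imidazole-promoted silylation (silyl ether protection) blocks the propargylic alcohol, so that the only free hydroxyl later available to direct the cycloaddition and to be iodinated is the primary allylic one.

Step 3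
Reactants: 5 ethyl 4-[(tert-butyldimethylsilyl)oxy]-2-methylidene-6-(trimethylsilyl)hex-5-ynoate
Product: 6 4-[(tert-butyldimethylsilyl)oxy]-2-methylidene-6-(trimethylsilyl)hex-5-yn-1-ol (racemic)
Conditions: i-Bu2AlH (2.2 equiv), CH2Cl2, −78 °C
Reagents that add atoms: none
Why: i-Bu2AlH reduces the conjugated ester in 1,2-fashion to the primary allylic alcohol at low temperature, where the silyl ether and the C-silyl alkyne are inert.

Step 4
Reactants: 7 (9Z,12Z)-octadeca-9,12-dien-1-ol (linoleyl alcohol)
Product: 9 (9Z,12Z)-octadeca-9,12-dienal oxime (E/Z mixture at C=N), via linoleyl aldehyde 8 (not isolated)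
Conditions: PhI(OAc)2, TEMPO (cat.), CH2Cl2, rt; aq. Na2S2O3 wash; then NH2OH·HCl, pyridine, EtOH, rt
Reagents that add atoms: hydroxylamine hydrochloride, NO.Cl
Why: The TEMPO/PhI(OAc)2 oxidation should stop at the aldehyde without acid or base that could move the skipped diene into conjugation, and the air-sensitive aldehyde is condensed at once with hydroxylamine (oxime formation) to the storable aldoxime.

Step 5
Reactants: 9 (9Z,12Z)-octadeca-9,12-dienal oxime; 6 4-[(tert-butyldimethylsilyl)oxy]-2-methylidene-6-(trimethylsilyl)hex-5-yn-1-ol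
Product: 12 [(5S)-5-{2-[(tert-butyldimethylsilyl)oxy]-4-(trimethylsilyl)but-3-yn-1-yl}-3-[(8Z,11Z)-heptadeca-8,11-dien-1-yl]-4,5-dihydro-1,2-oxazol-5-yl]methanol (epimers at the silyloxy carbon), via hydroximoyl chloride 10 (not isolated), via nitrile oxide 11 (not isolated)
Conditions: NCS, pyridine (cat.), CHCl3, rt; aqueous wash; then slow addition to 6, Et2Zn (2 equiv), (R,R)-diisopropyl tartrate (1 equiv), 1,4-dioxane, CHCl3, 0 °C
Reagents that add atoms: none
Why: N-chlorination and zinc-mediated loss of HCl generate the nitrile oxide, which adds to the zinc alkoxide of 6 in a hydroxyl-directed 1,3-dipolar (Huisgen) cycloaddition with oxygen bonding to the disubstituted alkene carbon; the zinc/(R,R)-tartrate template holds dipole and alkoxide together and presents one alkene face, which sets the quaternary carbon (later ring C5) as S.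

Step 6
Reactants: 12 the (5S)-hydroxymethyl isoxazoline
Product: 13 (5S)-5-{2-[(tert-butyldimethylsilyl)oxy]-4-(trimethylsilyl)but-3-yn-1-yl}-3-[(8Z,11Z)-heptadeca-8,11-dien-1-yl]-5-(iodomethyl)-4,5-dihydro-1,2-oxazole (epimers at the silyloxy carbon)
Conditions: I2, PPh3, imidazole, toluene, 60 °C
Reagents that add atoms: iodine, II
Why: The Appel reaction converts the primary, neopentyl-type alcohol into the iodide through an alkoxyphosphonium ion displaced by iodide; warming is needed for the hindered carbon, and no carbonyl group is present yet that could capture that ion.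

Step 7
Reactants: 13 the (5S)-iodomethyl isoxazoline bis-silyl compound
Product: 14 1-[(5S)-3-[(8Z,11Z)-heptadeca-8,11-dien-1-yl]-5-(iodomethyl)-4,5-dihydro-1,2-oxazol-5-yl]but-3-yn-2-ol (epimers at the carbinol carbon)
Conditions: Bu4NF, AcOH, THF, 0 °C to rt
Reagents that add atoms: none
Why: Fluoride-mediated desilylation removes the O-silyl and the C-silyl group in one operation, with acetic acid keeping the medium non-basic so that the isoxazoline and the primary iodide are untouched.

Step 8
Reactants: 14 1-[(5S)-3-[(8Z,11Z)-heptadeca-8,11-dien-1-yl]-5-(iodomethyl)-4,5-dihydro-1,2-oxazol-5-yl]but-3-yn-2-ol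
Product: 15 1-[(5S)-3-[(8Z,11Z)-heptadeca-8,11-dien-1-yl]-5-(iodomethyl)-4,5-dihydro-1,2-oxazol-5-yl]but-3-yn-2-one
Conditions: Dess–Martin periodinane, CH2Cl2, 0 °C to rt
Reagents that add atoms: none
Why: The Dess–Martin oxidation turns the propargylic alcohol into the terminal ynone under neutral conditions and removes the stereorandom carbinol centre, so that a single stereoisomer should result.

Step 9
Reactants: 15 1-[(5S)-3-[(8Z,11Z)-heptadeca-8,11-dien-1-yl]-5-(iodomethyl)-4,5-dihydro-1,2-oxazol-5-yl]but-3-yn-2-one
Product: 16 (5S)-3-[(8Z,11Z)-heptadeca-8,11-dien-1-yl]-1-oxa-2-azaspiro[4.5]deca-2,8-dien-7-one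
Conditions: (TMS)3SiH (1.3 equiv, syringe pump), Et3B (0.3 equiv), air, toluene (0.005 M), rt
Reagents that add atoms: none
Why: Ethyl radicals from Et3B/O2 start a chain in which a silyl radical abstracts iodine from 15; the nucleophilic primary radical at C4 adds to the terminal, electrophilic β-carbon (C3) of the ynone, and the resulting α-keto vinyl radical is reduced by (TMS)3SiH, which regenerates the silyl radical. The closest known reaction type is the Giese-type reductive radical conjugate addition in its endo-cyclising form on alkynones. The cyclohexenone ring closes in the 6-endo-dig mode. No stereocentre is formed: C5 is quaternary and keeps its configuration, and the cis geometry of the C2=C3 bond is dictated by the ring. The step needs attack at C3 instead of 5-exo attack at C2, which the polarisation of the ynone (carbonyl inside the forming ring, unsubstituted terminus) should secure, and it needs ring closure to outrun hydrogen transfer, which high dilution and slow addition of the comparatively slow donor (TMS)3SiH should secure.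

Step 10
Reactants: 16 (5S)-3-[(8Z,11Z)-heptadeca-8,11-dien-1-yl]-1-oxa-2-azaspiro[4.5]deca-2,8-dien-7-one
Product: 18 (5S)-5-hydroxy-5-[(10Z,13Z)-2-oxononadeca-10,13-dien-1-yl]cyclohex-2-en-1-one, via hydroxy imine 17 (not isolated)
Conditions: Mo(CO)6, MeCN/H2O (10:1), 80 °C
Reagents that add atoms: water, O
Why: Mo(CO)6 cleaves the weak N–O bond of the 2-isoxazoline reductively and the β-hydroxy imine hydrolyses in the wet medium (the isoxazoline route to aldols), which should free the tertiary alcohol and the side-chain ketone without reducing any alkene and without involving C5, so its S configuration is retained.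

Compound list
1 | ethyl 2-(bromomethyl)prop-2-enoate | CCOC(=O)C(=C)CBr | starting material
2 | 3-(trimethylsilyl)prop-2-ynal | C[Si](C)(C)C#CC=O | starting material
3 | [2-(ethoxycarbonyl)prop-2-en-1-yl]zinc bromide | CCOC(=O)C(=C)C[Zn]Br | intermediate
4 | ethyl 4-hydroxy-2-methylidene-6-(trimethylsilyl)hex-5-ynoate (racemic) | CCOC(=O)C(=C)CC(O)C#C[Si](C)(C)C | intermediate
5 | ethyl 4-[(tert-butyldimethylsilyl)oxy]-2-methylidene-6-(trimethylsilyl)hex-5-ynoate (racemic) | CCOC(=O)C(=C)CC(O[Si](C)(C)C(C)(C)C)C#C[Si](C)(C)C | intermediate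
6 | 4-[(tert-butyldimethylsilyl)oxy]-2-methylidene-6-(trimethylsilyl)hex-5-yn-1-ol (racemic) | C=C(CO)CC(O[Si](C)(C)C(C)(C)C)C#C[Si](C)(C)C | intermediate
7 | (9Z,12Z)-octadeca-9,12-dien-1-ol (linoleyl alcohol) | CCCCC/C=C\C/C=C\CCCCCCCCO | starting material
8 | (9Z,12Z)-octadeca-9,12-dienal | CCCCC/C=C\C/C=C\CCCCCCCC=O | intermediate
9 | (9Z,12Z)-octadeca-9,12-dienal oxime (E/Z mixture at C=N) | CCCCC/C=C\C/C=C\CCCCCCCC=NO | intermediate
10 | (9Z,12Z)-N-hydroxyoctadeca-9,12-dienimidoyl chloride | CCCCC/C=C\C/C=C\CCCCCCCC(Cl)=NO | intermediate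
11 | (9Z,12Z)-octadeca-9,12-dienenitrile oxide | CCCCC/C=C\C/C=C\CCCCCCCC#[N+][O-] | intermediate
12 | [(5S)-5-{2-[(tert-butyldimethylsilyl)oxy]-4-(trimethylsilyl)but-3-yn-1-yl}-3-[(8Z,11Z)-heptadeca-8,11-dien-1-yl]-4,5-dihydro-1,2-oxazol-5-yl]methanol (epimers at the silyloxy carbon) | CCCCC/C=C\C/C=C\CCCCCCCC1=NO[C@](CO)(CC(O[Si](C)(C)C(C)(C)C)C#C[Si](C)(C)C)C1 | intermediate
13 | (5S)-5-{2-[(tert-butyldimethylsilyl)oxy]-4-(trimethylsilyl)but-3-yn-1-yl}-3-[(8Z,11Z)-heptadeca-8,11-dien-1-yl]-5-(iodomethyl)-4,5-dihydro-1,2-oxazole (epimers at the silyloxy carbon) | CCCCC/C=C\C/C=C\CCCCCCCC1=NO[C@](CI)(CC(O[Si](C)(C)C(C)(C)C)C#C[Si](C)(C)C)C1 | intermediate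
14 | 1-[(5S)-3-[(8Z,11Z)-heptadeca-8,11-dien-1-yl]-5-(iodomethyl)-4,5-dihydro-1,2-oxazol-5-yl]but-3-yn-2-ol (epimers at the carbinol carbon) | CCCCC/C=C\C/C=C\CCCCCCCC1=NO[C@](CI)(CC(O)C#C)C1 | intermediate
15 | 1-[(5S)-3-[(8Z,11Z)-heptadeca-8,11-dien-1-yl]-5-(iodomethyl)-4,5-dihydro-1,2-oxazol-5-yl]but-3-yn-2-one | CCCCC/C=C\C/C=C\CCCCCCCC1=NO[C@](CI)(CC(=O)C#C)C1 | intermediate
16 | (5S)-3-[(8Z,11Z)-heptadeca-8,11-dien-1-yl]-1-oxa-2-azaspiro[4.5]deca-2,8-dien-7-one | CCCCC/C=C\C/C=C\CCCCCCCC1=NO[C@@]2(CC=CC(=O)C2)C1 | intermediate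
17 | (5S)-5-hydroxy-5-[(10Z,13Z)-2-iminononadeca-10,13-dien-1-yl]cyclohex-2-en-1-one | CCCCC/C=C\C/C=C\CCCCCCCC(=N)C[C@@]1(O)CC=CC(=O)C1 | intermediate
18 | (5S)-5-hydroxy-5-[(10Z,13Z)-2-oxononadeca-10,13-dien-1-yl]cyclohex-2-en-1-one | CCCCC/C=C\C/C=C\CCCCCCCC(=O)C[C@@]1(O)CC=CC(=O)C1 | target

Total step count: 10
Longest linear sequence: 9 steps (steps 1–3, then 5–10)

Steps most likely to fail

Step 5. The cycloaddition may lose facial control on a 2-substituted allylic alkoxide, and the aliphatic nitrile oxide may dimerise before it is trapped. The fallback replaces reagent control by resolution. Setting out from 9 and 6, the chloride 10 would be dehydrochlorinated with Et3N in CH2Cl2 in the presence of 6, a plain Huisgen cycloaddition with the same regiochemistry but no facial control, to give the C5-stereorandom cycloadduct F1. Preparative chromatography on a chiral stationary phase, collecting the (5S)-configured components, would return to 12.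

Step 9. The radical may attack the α-carbon (5-exo), take up hydrogen before ring closure, or open the isoxazoline by β-scission of the C5–O bond. The fallback forms the same C3–C4 bond by cross-coupling instead of conjugate radical addition. Setting out from 15, hydroiodination of the ynone (NaI, AcOH, rt) should give the (Z)-β-iodoenone F2. An intramolecular nickel-catalysed reductive cross-electrophile coupling of its vinyl and alkyl iodides (NiI2, 4,4'-di-tert-butyl-2,2'-bipyridine, Mn powder, DMA, rt) would then close the ring, with the regiochemistry fixed by the position of the vinyl iodide and no hydrogen donor present, and return to 16.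

Step 10. Under the hot molybdenum conditions the tertiary aldol may dehydrate towards an aromatic ring, or the enone may be reduced or complexed. The fallback masks the enone by a temporary change of oxidation level. Setting out from 16, a Luche reduction (NaBH4, CeCl3·7H2O, MeOH, −40 °C) should give the spirocyclic allylic alcohol F3. N–O cleavage with Mo(CO)6 in MeCN/H2O, now without an enone and without an aromatisation pathway, would give the dihydroxy ketone F4. Selective allylic oxidation with MnO2 in CH2Cl2, which leaves the tertiary alcohol alone, would return to 18.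

Further compounds
F1 | step 5 | [5-{2-[(tert-butyldimethylsilyl)oxy]-4-(trimethylsilyl)but-3-yn-1-yl}-3-[(8Z,11Z)-heptadeca-8,11-dien-1-yl]-4,5-dihydro-1,2-oxazol-5-yl]methanol (all four stereoisomers) | CCCCC/C=C\C/C=C\CCCCCCCC1=NOC(CO)(CC(O[Si](C)(C)C(C)(C)C)C#C[Si](C)(C)C)C1
F2 | step 9 | (3Z)-1-[(5S)-3-[(8Z,11Z)-heptadeca-8,11-dien-1-yl]-5-(iodomethyl)-4,5-dihydro-1,2-oxazol-5-yl]-4-iodobut-3-en-2-one | CCCCC/C=C\C/C=C\CCCCCCCC1=NO[C@](CI)(CC(=O)/C=C\I)C1
F3 | step 10 | (5S)-3-[(8Z,11Z)-heptadeca-8,11-dien-1-yl]-1-oxa-2-azaspiro[4.5]deca-2,8-dien-7-ol (epimers at C7) | CCCCC/C=C\C/C=C\CCCCCCCC1=NO[C@@]2(CC=CC(O)C2)C1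
F4 | step 10 | (10Z,13Z)-1-[(1R)-1,5-dihydroxycyclohex-3-en-1-yl]nonadeca-10,13-dien-2-one (epimers at C5 of the ring) | CCCCC/C=C\C/C=C\CCCCCCCC(=O)C[C@@]1(O)CC=CC(O)C1
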